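**The vessel.** The closed, stirred vessel takes starting material and free enzyme, and the gas is held at 5.2 mM, with none in solution at the start.

| setting | north-west | south | north-east | flask |
|---|---|---|---|---|
| starting material | 0.069 M | 0.069 M | 0.035 M | 0.069 M |
| gas | 5.2 mM (held) | 5.2 mM (held) | 5.2 mM (held) | 5.2 mM (held) |
| free enzyme | 20 µM | 31 µM | 14 µM | 14 µM |
| remark | run made earlier | run made earlier | run made earlier |  |

- north-west (time / min: target / %): 1.33: 3.1; 2.50: 6.8; 4.00: 11.0; 5.00: 13.5
- south (time / min: target / %): 1.33: 2.7; 2.50: 7.4; 4.00: 12.6; 5.00: 15.5
- north-east (time / min: target / %): 0.667: 2.3; 1.50: 6.9; 3.00: 13.2; 5.00: 25.4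

(scatter of a reading: 0.5 percentage points)

* apparent order in free enzyme when 5.0% of the starting material are converted (percent change of the rate of making target for one percent more free enzyme charged)
* factor on the rate of making target when 5.0% of the starting material are converted if free enzyme is charged twice over

- the analysis behind the earlier runs scatters by 0.5 percentage points, standard deviation
- at the start none of the gas is in solution

**The ladder.** Replace the south run's curve by its mean rate, the target made up to the last reading, 2.14 mM min⁻¹. At that rate, the south run makes target equal to its enzyme charge in 0.0145 min. The same mean rate, as an estimate, puts 5.0% conversion at 1.61 min and the whole charge at 32.3 min. So the conversion asked about lies inside the south readings, which end at 5.00 min. Check the error: the south slope from 2.50 min to 5.00 min is 2.24 mM min⁻¹, close to the mean.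

**The order.** Take the north-west mean the same way, 1.86 mM min⁻¹; its starting material charge equals the south one. Define the mean-rate order as the logarithm of the ratio of two mean rates over the logarithm of the ratio of their enzyme charges: 0.315. It carries the scatter of 0.5 percentage points on each reading. This reckoning expects an order near 0.315 and a factor of 1.24 for a doubled charge.

**The forecast.** The forecast gives 0.72 and 1.6, from slopes and “resistances in series”, so its order is higher than this reckoning's.

**The result.** The flask gives an order of 0.24 and a factor of 1.12. In the flask at 3.00 min, loaded enzyme, the resting state at that moment, holds 63.3% of the catalyst and free enzyme 8.14%.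

    starting material + free enzyme ⇌ first complex (K = 77.0 M⁻¹, k = 50000 M⁻¹ min⁻¹)
    first complex ⇌ loaded enzyme + first product (K = 0.0240 M, k = 2900 min⁻¹)
    second substrate + loaded enzyme ⇌ second complex (K = 180 M⁻¹, k = 37000 M⁻¹ s⁻¹)
    second complex → free enzyme + target (k = 1400 min⁻¹)
    gas ⇌ second substrate, rate k5*(csat - [second substrate]) (kL = 0.470 min⁻¹)

Scale the south mean to 14 µM with the mean-rate order: 1.66 mM min⁻¹. This flask's mean up to 6.00 min is 1.83 mM min⁻¹. The north-east run, with the same enzyme charge and 0.035 M of starting material, reads 1.78 mM min⁻¹.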